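# Total synthesis proposal for CNP0193924.1: ring B closed by oxidative coupling of a ketone bis-enolate

## Analysis of the target

The target (35) is a dibrominated tricarbocyclic triol. A trans-fused hydrindane (cyclopentane C8–C9–C10–C11–C16 fused along C11–C16 to the cyclohexane ring B, C11–C12–C13–C14–C15–C16) is joined through the secondary carbinol carbon C7 to a second cyclohexane, ring A (C1'–C6'). There are eight stereocentres: C8 (R), C11 (S), C12 (S), C15 (R) and C16 (S) on the hydrindane, C7 (R) on the linker, and C1' (R) and C4' (S) on ring A. On ring B the C11 methyl group, the equatorial bromine at C12 and the axial hydroxyl at C15 lie on one face; the C16 hydrogen and the C8 side chain lie on the other. On ring A the tertiary hydroxyl at C1' is axial and cis to the equatorial bromine at C4'. Both bromides are secondary and neopentylic (C12 next to quaternary C11, C4' next to the gem-dimethyl carbon C3'), so they cannot be made by substitution and are prone to Wagner–Meerwein shifts on ionisation; the two tertiary alcohols can dehydrate. The hard points are the trans ring fusion at a quaternary carbon, the two neopentylic C–Br centres, and C1', which sits in a nearly symmetrical ring far from the other stereocentres. The strategy rests on ring B: C12 and C15 are 1,4-related and only C13–C14 lies between their α-carbons, so ring B is a latent cyclohexane-1,4-dione whose C13–C14 bond can be made by joining the methyl carbons of acetyl groups on C11 and C16.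

## Retrosynthetic reasoning

**The two C–Br centres.** Both bromine-bearing carbons of 35 are returned to sp2 carbons by cutting the C12–H/C13–H and C4'–H/C5'–H bonds, which gives the bis(alkenyl bromide) 34. Substitution at these carbons is not possible, whereas an alkenyl bromide comes regiospecifically from a ketone that can enolise to one side only. The forward step is a hydrogen-atom-transfer hydrogenation that must add hydrogen at C12 and C4' on the face opposite the neighbouring axial methyl group. No alkyl bromide then has to survive any other step.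

**The C1' carbinol.** The tertiary hydroxyl at C1' is removed together with a C6'–H bond: 34 comes from the epoxy alcohol 33 by hydride opening at C6', and 33 from the dienyl carbinol 32 by epoxidation directed by the C7 hydroxyl. C1' has no neighbour within ring A that could control it; only the C7 carbinol is close enough. Adding a C7 nucleophile to a ring A ketone was set aside because the two faces of such a ketone differ only through a remote substituent.

**The C7–C1' bond and the C7 centre.** 32 is the Felkin–Anh hydride reduction product of the dienone 31, which comes by oxidation from the carbinol mixture 30, assembled from aldehyde 21 and dienyl triflate 28 by a chromium-mediated coupling. Passing through the ketone costs two steps but turns C7 into a substrate-controlled reduction: carbon adding to 21 should favour the wrong C7 epimer, hydride adding to 31 the right one.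

**The ring A fragment.** 28 already carries the ring A bromine as an alkenyl bromide. It comes from the β,γ-unsaturated ketone 26 by deprotonation at the doubly activated C6' and O-sulfonylation, 26 from the acetal 25, and 25 from ketone 22 through hydrazone 23. Ring A stays achiral until it is joined to C7, so no enantioselective fragment synthesis is needed.

**The hydrindane functional groups.** 21 goes back through alcohol 20 to silyl ether 19, whose alkenyl bromide comes from the C12 ketone of 16 through hydrazone 17. The C15 methyl carbinol of 16 is cut at C15–CH3 to give diketone 15. The C15 carbonyl has a methine neighbour and the C12 carbonyl a quaternary one, so a methyl nucleophile should choose C15; the syn-axial C11 methyl group forces equatorial entry, which gives the axial hydroxyl.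

**Ring B (key disconnection).** Ring B of 15 is opened at C13–C14, the one ring bond lying between two carbonyl α-carbons. This gives two methyl ketones, the trans-diacetylcyclopentane 13; the forward reaction is an oxidative coupling of its bis-enolate. A ring is removed and no stereocentre: the trans fusion of 15 is already the trans relationship of the acetyl groups in 13. The forward step must enolise both methyl groups rather than C16 and must close the ring in preference to intermolecular coupling.

**The trans relationship.** 13 is the C16 epimer of the all-cis diketone 12, which arises by cleaving the C12=C15 double bond of cyclobutene 10. The branch at C8 makes the epimerisation dependable: in 12 the C16 acetyl group is cis to both neighbours, in 13 only to the C11 methyl group. For this reason C8 carries its one-carbon branch from here on rather than a masked ketone. An acetal at C8 would sit β to the C15 carbonyl and could be expelled from the C16 enolate, would give C16 no thermodynamic bias, and would later require homologation of a ketone next to an epimerisable ring-fusion carbon.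

**C7–C8 and the absolute configuration.** Silyl ether 10 comes from alcohol 9, and 9 by hydroboration of the exocyclic alkene 7 from the convex face of the bicycle, which places C7 on the face of the four-membered ring as the target requires. Alkene 7 is made from racemic ketone 3 and the enantiopure sulfoximine 4 through adduct 6. The diastereomeric adducts are separated, so the methylenation doubles as the resolution.

**The bicycle.** 3 is cut at C11–C12 and C15–C16 into enone 1 and alkyne 2. The [2+2] photocycloaddition sets the quaternary carbon C11 and the cis relationship of C11 and C16 without an enolate alkylation.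

## Alternatives that were turned down

Alternative 1: Ring B and the five-membered ring are cut together at C11–C16 and C12–C13, opening the hydrindane to the open-chain bromo-trienone A1. On heating, or with Me2AlCl, the bromo-enone of A1 should add across its tethered diene to give the hydrindenone A2. In its favour, one step makes two rings, the quaternary C11 and the C12–Br bond, and the cis relation of C11–CH3 and bromine follows stereospecifically from the E dienophile. The chosen route reaches that relation only through the face selectivity of a hydrogen-atom transfer, so on this point the Diels–Alder route is stronger. Against it, the trans fusion needs an exo-type transition state of a trisubstituted β-bromo dienophile, and ketone-tethered trienes of this length commonly prefer the cis-fused product. Facial selectivity rests on C8 alone, and the β-bromo enone can lose bromide under Lewis acid. A2 also still needs Markovnikov hydration of C14=C15 with an axial hydroxyl and removal of the C10 carbonyl beside a secondary bromide. The chosen route offers instead a ring fusion fixed before ring closure, oxygen only at carbons that keep a heteroatom, and bromine that never meets a deoxygenation.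

Alternative 2: The five-membered ring is cut at C8–C16. The α-diazo-β-keto ester A3, built on a fully substituted ring B, would be decomposed by Rh2(OAc)4, and the carbenoid at C8 would insert into the equatorial C16–H bond to give the β-keto ester A4. In its favour, 1,5 C–H insertion to cyclopentanones is among the most dependable carbenoid reactions, proceeds with retention and can give a trans-fused hydrindanone. C7 also arrives as an ester, with C8 epimerisable to the more stable configuration. On the certainty of the ring closure this route is at least as secure as an enolate coupling. Against it, the difficulty moves into A3: a monocyclic cyclohexane that must already carry quaternary C11, the neopentylic bromide and the C15 tertiary ether in the right configuration with no ring fusion to direct them. The C16 methylene is flanked by two fully substituted carbons, and C12–H and the C11 methyl group are also 1,5 to the carbenoid. The C9 carbonyl of A4 must then be deleted next to an alkyl bromide. The chosen route builds ring B on a rigid bicyclic template, uses both carbonyl groups and leaves no redundant oxygen.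

Alternative 3: C8–C16 and C10–C11 are cut without opening a ring. The magnesium alkoxide of the 4-hydroxy enone A5 would direct the alkenylmagnesium reagent from bromide A6 to C16 on the face of the oxygen. The enolate would then be allylated at C11 anti to the new substituent, giving A7, and ring-closing metathesis would make the five-membered ring. In its favour, this is the shortest way to a ring B that already has the C15 carbinol, the C12 carbonyl and both ring-fusion centres with the correct relative configuration. In step count to the hydrindane it is better than the chosen route. Against it, the quaternary centre must come from C-allylation of a tetrasubstituted magnesium enolate beside a free alkoxide, where proton transfer and O-alkylation compete. A5 must be obtained as one enantiomer. C8 becomes an alkene carbon after metathesis, so its configuration would depend on a late hydrogenation. The chosen route offers a quaternary carbon made by cycloaddition, a ring fusion under thermodynamic control and a C8 centre set early on a rigid bicycle, at the price of more steps.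

Key step: step 8

## Route

Remarks: the locants C7–C16 and C1'–C6' of the analysis are kept for all intermediates. Compound 3 is racemic and its SMILES shows the enantiomer that is carried on. Compounds 4 and 22 are taken to be catalogue compounds.

Step 1
Reactants: 1 3-methylcyclopent-2-en-1-one; 2 but-2-yne
Product: 3 rac-(1S,5S)-5,6,7-trimethylbicyclo[3.2.0]hept-6-en-2-one
Conditions: hν (Hg lamp, uranium-glass filter), 2 (5 equiv), CH2Cl2, –20 °C, to partial conversion
Reagents that add atoms: none
Why: Enone–alkyne [2+2] photocycloaddition through the enone triplet; the five-membered ring allows only a cis-fused cyclobutene, so quaternary C11 and C16 are set relative to each other, and the symmetrical alkyne leaves no regiochemical question. Long-wavelength light and incomplete conversion limit the secondary 1,3-acyl shift of the β,γ-unsaturated ketone product.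

Step 2
Reactants: 3 rac-(1S,5S)-5,6,7-trimethylbicyclo[3.2.0]hept-6-en-2-one; 4 (S)-N,S-dimethyl-S-phenylsulfoximine
Product: 6 (1S,2R,5S)-5,6,7-trimethyl-2-{[(S)-N-methyl-S-phenylsulfonimidoyl]methyl}bicyclo[3.2.0]hept-6-en-2-ol, via lithiated sulfoximine 5 (not isolated)
Conditions: 4, n-BuLi, THF, 0 °C; then 3, –78 °C; NH4Cl; separation of the two diastereomers on SiO2
Reagents that add atoms: none
Why: Sulfoximine resolution (Johnson): the lithiated sulfoximine adds to the carbonyl from the convex face, so each enantiomer of 3 should give essentially one β-hydroxysulfoximine, and the two diastereomers can be separated on silica. The adduct of the (1S,5S)-ketone is kept (assignment by crystallography or correlation); the S-methyl carbon of 4 becomes C7.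

Step 3
Reactants: 6 (1S,2R,5S)-5,6,7-trimethyl-2-{[(S)-N-methyl-S-phenylsulfonimidoyl]methyl}bicyclo[3.2.0]hept-6-en-2-ol
Product: 7 (1S,5S)-5,6,7-trimethyl-2-methylidenebicyclo[3.2.0]hept-6-ene
Conditions: Al(Hg), AcOH, THF/H2O, 23 °C
Reagents that add atoms: none
Why: Reductive elimination of the β-hydroxysulfoximine with aluminium amalgam (Johnson methylenation) gives the exocyclic alkene under conditions that leave the cyclobutene and the ring-fusion centres untouched.

Step 4
Reactants: 7 (1S,5S)-5,6,7-trimethyl-2-methylidenebicyclo[3.2.0]hept-6-ene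
Product: 9 [(1S,2R,5S)-5,6,7-trimethylbicyclo[3.2.0]hept-6-en-2-yl]methanol, via B-alkyl-9-BBN adduct 8 (not isolated)
Conditions: 9-BBN, THF, 0 → 23 °C; then NaOH, H2O2, 0 °C
Reagents that add atoms: hydrogen peroxide, OO
Why: Hydroboration–oxidation: 9-BBN does not react with the tetrasubstituted cyclobutene and adds to the 1,1-disubstituted alkene from the convex face, opposite the four-membered ring on the adjacent carbon. Hydrogen therefore enters C8 on the face of C16–H and the CH2OH group ends cis to the cyclobutene, which is the C8 configuration of the target (R).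

Step 5
Reactants: 9 [(1S,2R,5S)-5,6,7-trimethylbicyclo[3.2.0]hept-6-en-2-yl]methanol
Product: 10 tert-butyl(dimethyl){[(1S,2R,5S)-5,6,7-trimethylbicyclo[3.2.0]hept-6-en-2-yl]methoxy}silane
Conditions: TBSCl, imidazole, DMF, 23 °C
Reagents that add atoms: tert-butyldimethylsilyl chloride, CC(C)(C)[Si](C)(C)Cl
Why: Silylation of the primary alcohol; the tert-butyldimethylsilyl ether is inert to ozone, methoxide, amide base, organocerium reagent, hydrazine and bromine.

Step 6
Reactants: 10 tert-butyl(dimethyl){[(1S,2R,5S)-5,6,7-trimethylbicyclo[3.2.0]hept-6-en-2-yl]methoxy}silane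
Product: 12 1,1'-[(1S,2R,3R)-3-({[tert-butyl(dimethyl)silyl]oxy}methyl)-1-methylcyclopentane-1,2-diyl]di(ethan-1-one), via secondary ozonide 11 (not isolated)
Conditions: O3, CH2Cl2, –78 °C; then PPh3, –78 → 23 °C
Reagents that add atoms: ozone, [O-][O+]=O
Why: Ozonolysis with reductive work-up; the strained, electron-rich tetrasubstituted alkene is the only site of attack and both acetyl groups appear at once. C11 and C16 are untouched, so the CH2OSi group and the two acetyl groups all lie on one face.

Step 7
Reactants: 12 1,1'-[(1S,2R,3R)-3-({[tert-butyl(dimethyl)silyl]oxy}methyl)-1-methylcyclopentane-1,2-diyl]di(ethan-1-one)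
Product: 13 1,1'-[(1S,2S,3R)-3-({[tert-butyl(dimethyl)silyl]oxy}methyl)-1-methylcyclopentane-1,2-diyl]di(ethan-1-one)
Conditions: NaOMe (0.2 equiv), MeOH, 23 °C
Reagents that add atoms: none
Why: Thermodynamic epimerisation through the C16 enolate, the only stereocentre that can enolise: the C16 acetyl group leaves the face it shares with the C8 side chain and the C11 acetyl group for the face of C8–H and C11–CH3. The aldol closure open to 1,4-diketones is here a disfavoured 5-(enolendo)-exo-trig process and would in 13 lead to a trans-fused bicyclo[3.3.0]octane, so mild base should leave the methyl ketones alone.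

Step 8
Reactants: 13 1,1'-[(1S,2S,3R)-3-({[tert-butyl(dimethyl)silyl]oxy}methyl)-1-methylcyclopentane-1,2-diyl]di(ethan-1-one)
Product: 15 (1R,3aS,7aS)-1-({[tert-butyl(dimethyl)silyl]oxy}methyl)-3a-methyloctahydro-1H-indene-4,7-dione, via dilithium bis-enolate 14 (not isolated)
Conditions: LiN(iPr)2 (2.3 equiv), THF, –78 °C, 0.02 M; then CuCl2 (2.3 equiv), DMF, –78 → –20 °C
Reagents that add atoms: none
Why: Kinetic double deprotonation removes one proton from each acetyl methyl group (C13 and C14) and not the hindered C16 methine, giving the dilithium bis-enolate 14. Divalent copper oxidises one enolate to an α-keto radical, which adds to the terminal carbon of the second enolate; a second one-electron oxidation of the resulting ketyl gives the 1,4-diketone, and two equivalents of CuCl2 end as CuCl. The closest known reaction type is the intramolecular Saegusa-type oxidative coupling of ketone dienolates with CuCl2 or FeCl3 to cyclic 1,4-diketones. Ring B is closed by C13–C14 bond formation in a 6-endo-trig radical–enolate combination, the only mode that joins the two nucleophilic termini. No stereocentre is created: the trans ring fusion is the trans relationship of the acetyl groups of 13 and needs no kinetic control here. The selectivities needed are methyl-over-methine enolisation, secured by kinetic base at –78 °C and the congestion around C16–H, and intra- over intermolecular coupling, secured by high dilution and the 1,2-placement of the acetyl groups. Aldol closure of a mono-enolate is not a competitor because it would be a 5-(enolendo)-exo-trig attack leading to a trans-fused bicyclo[3.3.0]octane. The product carries its ketones at C12 and C15, the positions of the bromide and of the methyl carbinol.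

Step 9
Reactants: 15 (1R,3aS,7aS)-1-({[tert-butyl(dimethyl)silyl]oxy}methyl)-3a-methyloctahydro-1H-indene-4,7-dione
Product: 16 (1R,3aS,7R,7aS)-1-({[tert-butyl(dimethyl)silyl]oxy}methyl)-7-hydroxy-3a,7-dimethyloctahydro-4H-inden-4-one
Conditions: MeMgBr (1.2 equiv), CeCl3, THF, –78 °C
Reagents that add atoms: methylmagnesium bromide, C[Mg]Br
Why: Organocerium 1,2-addition: the C15 carbonyl has a methine neighbour, the C12 carbonyl a quaternary one with an axial methyl group beside its equatorial approach, so one equivalent should react at C15, and the low basicity of the cerium reagent avoids enolisation toward C16. Axial approach to C15 is blocked by the syn-axial C11 methyl group, so the new methyl group enters equatorially and the hydroxyl is axial, cis to the angular methyl group (15R).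

Step 10
Reactants: 16 (1R,3aS,7R,7aS)-1-({[tert-butyl(dimethyl)silyl]oxy}methyl)-7-hydroxy-3a,7-dimethyloctahydro-4H-inden-4-one
Product: 17 (3R,3aS,4R,7aS)-3-({[tert-butyl(dimethyl)silyl]oxy}methyl)-7-hydrazinylidene-4,7a-dimethyloctahydro-1H-inden-4-ol
Conditions: N2H4·H2O (excess), Et3N, EtOH, 80 °C
Reagents that add atoms: hydrazine, NN
Why: Hydrazone formation; excess hydrazine drives condensation at the hindered ketone and suppresses azine formation, and the silyl ether and tertiary alcohol are inert.

Step 11
Reactants: 17 (3R,3aS,4R,7aS)-3-({[tert-butyl(dimethyl)silyl]oxy}methyl)-7-hydrazinylidene-4,7a-dimethyloctahydro-1H-inden-4-ol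
Product: 19 (3R,3aS,4R,7aS)-7-bromo-3-({[tert-butyl(dimethyl)silyl]oxy}methyl)-4,7a-dimethyl-2,3,3a,4,5,7a-hexahydro-1H-inden-4-ol, via diazoalkane 18 (not isolated)
Conditions: Br2, 2-tert-butyl-1,1,3,3-tetramethylguanidine (BTMG), CH2Cl2, 0 → 23 °C, hydrazone added slowly
Reagents that add atoms: bromine, BrBr
Why: Barton vinyl halide synthesis: bromine oxidises the hydrazone to the diazoalkane, which is brominated, loses N2 and then the C13 proton, the only β-hydrogen, so the alkenyl bromide can form in one position only. Transannular capture of the C12 cation by the C15 hydroxyl would need a boat with an eclipsed C11–C16 bond, which the trans-fused five-membered ring forbids.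

Step 12
Reactants: 19 (3R,3aS,4R,7aS)-7-bromo-3-({[tert-butyl(dimethyl)silyl]oxy}methyl)-4,7a-dimethyl-2,3,3a,4,5,7a-hexahydro-1H-inden-4-ol
Product: 20 (3R,3aS,4R,7aS)-7-bromo-3-(hydroxymethyl)-4,7a-dimethyl-2,3,3a,4,5,7a-hexahydro-1H-inden-4-ol
Conditions: HF·pyridine, THF, 0 → 23 °C
Reagents that add atoms: none
Why: Fluoride cleavage of the primary silyl ether; the alkenyl bromide and the tertiary alcohol do not react with HF·pyridine at this temperature.

Step 13
Reactants: 20 (3R,3aS,4R,7aS)-7-bromo-3-(hydroxymethyl)-4,7a-dimethyl-2,3,3a,4,5,7a-hexahydro-1H-inden-4-ol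
Product: 21 (1R,3aS,7R,7aS)-4-bromo-7-hydroxy-3a,7-dimethyl-2,3,3a,6,7,7a-hexahydro-1H-indene-1-carbaldehyde
Conditions: Dess–Martin periodinane, NaHCO3, CH2Cl2, 0 → 23 °C
Reagents that add atoms: none
Why: Dess–Martin oxidation; only the primary hydroxyl can be oxidised. C8 already has the more stable configuration (CHO trans to C15 on C16), so the α-centre is not at risk, and a lactol with the C15 hydroxyl would be a trans-fused bicyclo[3.3.0] system and should not form.

Step 14
Reactants: 22 7,7-dimethyl-1,4-dioxaspiro[4.5]decan-8-one
Product: 23 (7,7-dimethyl-1,4-dioxaspiro[4.5]decan-8-ylidene)hydrazine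
Conditions: N2H4·H2O (excess), Et3N, EtOH, 80 °C
Reagents that add atoms: hydrazine, NN
Why: Hydrazone formation at the neopentylic ketone; the dioxolane is stable to hydrazine and base.

Step 15
Reactants: 23 (7,7-dimethyl-1,4-dioxaspiro[4.5]decan-8-ylidene)hydrazine
Product: 25 8-bromo-7,7-dimethyl-1,4-dioxaspiro[4.5]dec-8-ene, via diazoalkane 24 (not isolated)
Conditions: Br2, 2-tert-butyl-1,1,3,3-tetramethylguanidine (BTMG), CH2Cl2, 0 → 23 °C
Reagents that add atoms: bromine, BrBr
Why: Barton vinyl halide synthesis as in step 11; C3' is quaternary, so elimination can only take a C5' proton, and the excess guanidine base protects the acetal from HBr.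

Step 16
Reactants: 25 8-bromo-7,7-dimethyl-1,4-dioxaspiro[4.5]dec-8-ene
Product: 26 4-bromo-5,5-dimethylcyclohex-3-en-1-one
Conditions: 1 M HCl, THF, 0 → 23 °C
Reagents that add atoms: water, O
Why: Acid hydrolysis of the dioxolane; the alkenyl bromide is inert to dilute acid, and the β,γ-unsaturated ketone is used directly so that the double bond does not move into conjugation.

Step 17
Reactants: 26 4-bromo-5,5-dimethylcyclohex-3-en-1-one
Product: 28 4-bromo-5,5-dimethylcyclohexa-1,3-dien-1-yl trifluoromethanesulfonate, via lithium dienolate 27 (not isolated)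
Conditions: LiN(iPr)2, THF, –78 °C; then PhNTf2, –78 → 0 °C
Reagents that add atoms: N-phenylbis(trifluoromethanesulfonimide), O=S(=O)(N(c1ccccc1)S(=O)(=O)C(F)(F)F)C(F)(F)F
Why: Enol triflate formation: the C6' protons are both α to the carbonyl and allylic, so the amide base removes one of them in preference to the neopentylic C2' protons, and the dienolate is sulfonylated on oxygen to give the 2-sulfonyloxy-1,3-diene.

Step 18
Reactants: 21 (1R,3aS,7R,7aS)-4-bromo-7-hydroxy-3a,7-dimethyl-2,3,3a,6,7,7a-hexahydro-1H-indene-1-carbaldehyde; 28 4-bromo-5,5-dimethylcyclohexa-1,3-dien-1-yl trifluoromethanesulfonate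
Product: 30 (4-bromo-5,5-dimethylcyclohexa-1,3-dien-1-yl)[(1R,3aS,7R,7aS)-4-bromo-7-hydroxy-3a,7-dimethyl-2,3,3a,6,7,7a-hexahydro-1H-inden-1-yl]methanol as both C7 epimers, via dienylchromium dichloride 29 (not isolated)
Conditions: CrCl2 (6 equiv), NiCl2 (2 mol%), DMF, 23 °C
Reagents that add atoms: none
Why: Nozaki–Hiyama–Kishi coupling: zerovalent nickel inserts into the unhindered C–OTf bond rather than into the two C–Br bonds, each flanked by a quaternary carbon, and after transmetalation the alkenylchromium species (trivalent chromium) adds only to the aldehyde, not to hydroxyl or alkenyl bromide. The Felkin–Anh model predicts mainly the 7S carbinol; the ratio does not matter because C7 is oxidised in step 19.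

Step 19
Reactants: 30 (4-bromo-5,5-dimethylcyclohexa-1,3-dien-1-yl)[(1R,3aS,7R,7aS)-4-bromo-7-hydroxy-3a,7-dimethyl-2,3,3a,6,7,7a-hexahydro-1H-inden-1-yl]methanol as both C7 epimers
Product: 31 (4-bromo-5,5-dimethylcyclohexa-1,3-dien-1-yl)[(1R,3aS,7R,7aS)-4-bromo-7-hydroxy-3a,7-dimethyl-2,3,3a,6,7,7a-hexahydro-1H-inden-1-yl]methanone
Conditions: Dess–Martin periodinane, NaHCO3, CH2Cl2, 0 °C
Reagents that add atoms: none
Why: Dess–Martin oxidation of the allylic secondary alcohol; both C7 epimers converge on one dienone and the tertiary alcohol cannot react.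

Step 20
Reactants: 31 (4-bromo-5,5-dimethylcyclohexa-1,3-dien-1-yl)[(1R,3aS,7R,7aS)-4-bromo-7-hydroxy-3a,7-dimethyl-2,3,3a,6,7,7a-hexahydro-1H-inden-1-yl]methanone
Product: 32 (R)-(4-bromo-5,5-dimethylcyclohexa-1,3-dien-1-yl)[(1R,3aS,7R,7aS)-4-bromo-7-hydroxy-3a,7-dimethyl-2,3,3a,6,7,7a-hexahydro-1H-inden-1-yl]methanol
Conditions: NaBH4, CeCl3·7H2O, MeOH, –78 °C
Reagents that add atoms: none
Why: Luche 1,2-reduction under Felkin–Anh control: with C16, the larger α-substituent, anti to the incoming hydride and the carbonyl oxygen on the side of C9, hydride passes C8–H and gives the 7R alcohol, the epimer opposite to the one favoured when carbon adds to the aldehyde. The cerium salt keeps the reduction 1,2 and leaves the alkenyl bromides alone.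

Step 21
Reactants: 32 (R)-(4-bromo-5,5-dimethylcyclohexa-1,3-dien-1-yl)[(1R,3aS,7R,7aS)-4-bromo-7-hydroxy-3a,7-dimethyl-2,3,3a,6,7,7a-hexahydro-1H-inden-1-yl]methanol
Product: 33 (R)-[(1R,6R)-4-bromo-3,3-dimethyl-7-oxabicyclo[4.1.0]hept-4-en-1-yl][(1R,3aS,7R,7aS)-4-bromo-7-hydroxy-3a,7-dimethyl-2,3,3a,6,7,7a-hexahydro-1H-inden-1-yl]methanol
Conditions: VO(acac)2 (5 mol%), t-BuOOH, CH2Cl2, 0 °C
Reagents that add atoms: tert-butyl hydroperoxide, CC(C)(C)OO
Why: Hydroxyl-directed epoxidation: only the C1'=C6' bond is allylic to the C7 hydroxyl, and the two bromoalkenes are electron-poor. Allylic 1,2-strain between C2'H2 and the C8 ring places C7–H in the plane of the alkene, so oxygen is delivered to the face that gives the erythro epoxy alcohol, which is 1'R for the 7R carbinol.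

Step 22
Reactants: 33 (R)-[(1R,6R)-4-bromo-3,3-dimethyl-7-oxabicyclo[4.1.0]hept-4-en-1-yl][(1R,3aS,7R,7aS)-4-bromo-7-hydroxy-3a,7-dimethyl-2,3,3a,6,7,7a-hexahydro-1H-inden-1-yl]methanol
Product: 34 (1R)-4-bromo-1-{(R)-[(1R,3aS,7R,7aS)-4-bromo-7-hydroxy-3a,7-dimethyl-2,3,3a,6,7,7a-hexahydro-1H-inden-1-yl](hydroxy)methyl}-5,5-dimethylcyclohex-3-en-1-ol
Conditions: LiAlH4, Et2O, 0 °C
Reagents that add atoms: none
Why: SN2 opening of the epoxide by hydride at C6', the allylic secondary carbon; C1' is fully substituted and the SN2' terminus C4' carries bromine next to a quaternary carbon. The C1'–O bond is untouched, so C1' keeps its configuration, and alkenyl bromides are inert to LiAlH4 at 0 °C.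

Step 23
Reactants: 34 (1R)-4-bromo-1-{(R)-[(1R,3aS,7R,7aS)-4-bromo-7-hydroxy-3a,7-dimethyl-2,3,3a,6,7,7a-hexahydro-1H-inden-1-yl](hydroxy)methyl}-5,5-dimethylcyclohex-3-en-1-ol
Product: 35 (1R,4S)-4-bromo-1-{(R)-[(1R,3aS,4S,7R,7aS)-4-bromo-7-hydroxy-3a,7-dimethyloctahydro-1H-inden-1-yl](hydroxy)methyl}-3,3-dimethylcyclohexan-1-ol
Conditions: Co(acac)2, t-BuOOH, Et3SiH, 1,4-cyclohexadiene, n-PrOH, 22 °C
Reagents that add atoms: none
Why: Hydrogen-atom-transfer hydrogenation of alkenyl halides (Mukaiyama-type cobalt hydride): H· adds to C13 and to C5', giving the α-bromo radicals at C12 and C4' and never a β-bromo radical that could lose bromine. Each radical takes its second hydrogen from 1,4-cyclohexadiene axially, on the face opposite the adjacent axial methyl group (C11–CH3 on ring B; the axial C3' methyl group of the ring A chair that has the C7 substituent equatorial). Both bromines should therefore end equatorial, cis to C11–CH3 (12S) and cis to the axial C1' hydroxyl (4'S).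

## Compound list

1 | 3-methylcyclopent-2-en-1-one | CC1=CC(=O)CC1 | starting material
2 | but-2-yne | CC#CC | starting material
3 | rac-(1S,5S)-5,6,7-trimethylbicyclo[3.2.0]hept-6-en-2-one (racemate; the enantiomer carried on is drawn) | O=C1CC[C@]2(C)C(C)=C(C)[C@H]12 | intermediate
4 | (S)-N,S-dimethyl-S-phenylsulfoximine | C[S@@](=O)(=NC)c1ccccc1 | starting material
5 | {[(S)-N-methyl-S-phenylsulfonimidoyl]methyl}lithium | [Li]C[S@@](=O)(=NC)c1ccccc1 | intermediate
6 | (1S,2R,5S)-5,6,7-trimethyl-2-{[(S)-N-methyl-S-phenylsulfonimidoyl]methyl}bicyclo[3.2.0]hept-6-en-2-ol | O[C@]1(C[S@@](=O)(=NC)c3ccccc3)CC[C@]2(C)C(C)=C(C)[C@H]12 | intermediate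
7 | (1S,5S)-5,6,7-trimethyl-2-methylidenebicyclo[3.2.0]hept-6-ene | C=C1CC[C@]2(C)C(C)=C(C)[C@H]12 | intermediate
8 | 9-{[(1S,2R,5S)-5,6,7-trimethylbicyclo[3.2.0]hept-6-en-2-yl]methyl}-9-borabicyclo[3.3.1]nonane | B3(C4CCCC3CCC4)C[C@@H]1CC[C@]2(C)C(C)=C(C)[C@H]12 | intermediate
9 | [(1S,2R,5S)-5,6,7-trimethylbicyclo[3.2.0]hept-6-en-2-yl]methanol | OC[C@@H]1CC[C@]2(C)C(C)=C(C)[C@H]12 | intermediate
10 | tert-butyl(dimethyl){[(1S,2R,5S)-5,6,7-trimethylbicyclo[3.2.0]hept-6-en-2-yl]methoxy}silane | CC(C)(C)[Si](C)(C)OC[C@@H]1CC[C@]2(C)C(C)=C(C)[C@H]12 | intermediate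
11 | secondary ozonide of 10 (1,2,4-trioxolane bridging C12 and C15, cis-fused to the cyclopentane; the two acetal carbons are not assigned, either form gives 12) | CC(C)(C)[Si](C)(C)OC[C@@H]1CC[C@]2(C)C3(C)OOC(C)(O3)[C@H]12 | intermediate
12 | 1,1'-[(1S,2R,3R)-3-({[tert-butyl(dimethyl)silyl]oxy}methyl)-1-methylcyclopentane-1,2-diyl]di(ethan-1-one) (acetyl groups cis) | CC(C)(C)[Si](C)(C)OC[C@@H]1CC[C@](C)(C(C)=O)[C@@H]1C(C)=O | intermediate
13 | 1,1'-[(1S,2S,3R)-3-({[tert-butyl(dimethyl)silyl]oxy}methyl)-1-methylcyclopentane-1,2-diyl]di(ethan-1-one) (acetyl groups trans) | CC(C)(C)[Si](C)(C)OC[C@@H]1CC[C@](C)(C(C)=O)[C@H]1C(C)=O | intermediate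
14 | dilithium bis-enolate of 13 (both acetyl groups as lithium enolates at C13 and C14) | CC(C)(C)[Si](C)(C)OC[C@@H]1CC[C@](C)(C(=C)O[Li])[C@H]1C(=C)O[Li] | intermediate
15 | (1R,3aS,7aS)-1-({[tert-butyl(dimethyl)silyl]oxy}methyl)-3a-methyloctahydro-1H-indene-4,7-dione | CC(C)(C)[Si](C)(C)OC[C@@H]1CC[C@]2(C)C(=O)CCC(=O)[C@@H]12 | intermediate
16 | (1R,3aS,7R,7aS)-1-({[tert-butyl(dimethyl)silyl]oxy}methyl)-7-hydroxy-3a,7-dimethyloctahydro-4H-inden-4-one | CC(C)(C)[Si](C)(C)OC[C@@H]1CC[C@]2(C)C(=O)CC[C@@](C)(O)[C@@H]12 | intermediate
17 | (3R,3aS,4R,7aS)-3-({[tert-butyl(dimethyl)silyl]oxy}methyl)-7-hydrazinylidene-4,7a-dimethyloctahydro-1H-inden-4-ol (C=N geometry not assigned) | CC(C)(C)[Si](C)(C)OC[C@@H]1CC[C@]2(C)C(=NN)CC[C@@](C)(O)[C@@H]12 | intermediate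
18 | (3R,3aS,4R,7aS)-3-({[tert-butyl(dimethyl)silyl]oxy}methyl)-7-diazo-4,7a-dimethyloctahydro-1H-inden-4-ol | CC(C)(C)[Si](C)(C)OC[C@@H]1CC[C@]2(C)C(=[N+]=[N-])CC[C@@](C)(O)[C@@H]12 | intermediate
19 | (3R,3aS,4R,7aS)-7-bromo-3-({[tert-butyl(dimethyl)silyl]oxy}methyl)-4,7a-dimethyl-2,3,3a,4,5,7a-hexahydro-1H-inden-4-ol | CC(C)(C)[Si](C)(C)OC[C@@H]1CC[C@]2(C)C(Br)=CC[C@@](C)(O)[C@@H]12 | intermediate
20 | (3R,3aS,4R,7aS)-7-bromo-3-(hydroxymethyl)-4,7a-dimethyl-2,3,3a,4,5,7a-hexahydro-1H-inden-4-ol | OC[C@@H]1CC[C@]2(C)C(Br)=CC[C@@](C)(O)[C@@H]12 | intermediate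
21 | (1R,3aS,7R,7aS)-4-bromo-7-hydroxy-3a,7-dimethyl-2,3,3a,6,7,7a-hexahydro-1H-indene-1-carbaldehyde | O=C[C@@H]1CC[C@]2(C)C(Br)=CC[C@@](C)(O)[C@@H]12 | intermediate
22 | 7,7-dimethyl-1,4-dioxaspiro[4.5]decan-8-one | CC1(C)CC2(CCC1=O)OCCO2 | starting material
23 | (7,7-dimethyl-1,4-dioxaspiro[4.5]decan-8-ylidene)hydrazine | CC1(C)CC2(CCC1=NN)OCCO2 | intermediate
24 | 8-diazo-7,7-dimethyl-1,4-dioxaspiro[4.5]decane | CC1(C)CC2(CCC1=[N+]=[N-])OCCO2 | intermediate
25 | 8-bromo-7,7-dimethyl-1,4-dioxaspiro[4.5]dec-8-ene | CC1(C)CC2(CC=C1Br)OCCO2 | intermediate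
26 | 4-bromo-5,5-dimethylcyclohex-3-en-1-one | CC1(C)CC(=O)CC=C1Br | intermediate
27 | lithium 4-bromo-5,5-dimethylcyclohexa-1,3-dien-1-olate | CC1(C)CC(O[Li])=CC=C1Br | intermediate
28 | 4-bromo-5,5-dimethylcyclohexa-1,3-dien-1-yl trifluoromethanesulfonate | CC1(C)CC(OS(=O)(=O)C(F)(F)F)=CC=C1Br | intermediate
29 | (4-bromo-5,5-dimethylcyclohexa-1,3-dien-1-yl)chromium dichloride (trivalent chromium, solvated) | CC1(C)CC(=CC=C1Br)[Cr](Cl)Cl | intermediate
30 | (4-bromo-5,5-dimethylcyclohexa-1,3-dien-1-yl)[(1R,3aS,7R,7aS)-4-bromo-7-hydroxy-3a,7-dimethyl-2,3,3a,6,7,7a-hexahydro-1H-inden-1-yl]methanol, both C7 epimers | CC1(C)CC(=CC=C1Br)C(O)[C@@H]2CC[C@]3(C)C(Br)=CC[C@@](C)(O)[C@@H]23 | intermediate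
31 | (4-bromo-5,5-dimethylcyclohexa-1,3-dien-1-yl)[(1R,3aS,7R,7aS)-4-bromo-7-hydroxy-3a,7-dimethyl-2,3,3a,6,7,7a-hexahydro-1H-inden-1-yl]methanone | CC1(C)CC(=CC=C1Br)C(=O)[C@@H]2CC[C@]3(C)C(Br)=CC[C@@](C)(O)[C@@H]23 | intermediate
32 | (R)-(4-bromo-5,5-dimethylcyclohexa-1,3-dien-1-yl)[(1R,3aS,7R,7aS)-4-bromo-7-hydroxy-3a,7-dimethyl-2,3,3a,6,7,7a-hexahydro-1H-inden-1-yl]methanol | CC1(C)CC(=CC=C1Br)[C@H](O)[C@@H]2CC[C@]3(C)C(Br)=CC[C@@](C)(O)[C@@H]23 | intermediate
33 | (R)-[(1R,6R)-4-bromo-3,3-dimethyl-7-oxabicyclo[4.1.0]hept-4-en-1-yl][(1R,3aS,7R,7aS)-4-bromo-7-hydroxy-3a,7-dimethyl-2,3,3a,6,7,7a-hexahydro-1H-inden-1-yl]methanol | CC1(C)C[C@]2([C@H](O)[C@@H]3CC[C@]4(C)C(Br)=CC[C@@](C)(O)[C@@H]34)O[C@@H]2C=C1Br | intermediate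
34 | (1R)-4-bromo-1-{(R)-[(1R,3aS,7R,7aS)-4-bromo-7-hydroxy-3a,7-dimethyl-2,3,3a,6,7,7a-hexahydro-1H-inden-1-yl](hydroxy)methyl}-5,5-dimethylcyclohex-3-en-1-ol | CC1(C)C[C@@](O)([C@H](O)[C@@H]2CC[C@]3(C)C(Br)=CC[C@@](C)(O)[C@@H]23)CC=C1Br | intermediate
35 | (1R,4S)-4-bromo-1-{(R)-[(1R,3aS,4S,7R,7aS)-4-bromo-7-hydroxy-3a,7-dimethyloctahydro-1H-inden-1-yl](hydroxy)methyl}-3,3-dimethylcyclohexan-1-ol (CNP0193924.1) | CC1(C)C[C@@](O)([C@H](O)[C@@H]2CC[C@]3(C)[C@@H](Br)CC[C@@](C)(O)[C@@H]23)CC[C@@H]1Br | target

## Step count and least certain steps

Total: 23 steps. Longest linear sequence: 19 steps (steps 1–13 and 18–23). The ring A fragment 28 takes 4 steps (14–17) from 22.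

**Step 8 (key step).** The most likely failure is chlorine transfer from CuCl2 to the enolate or radical, or intermolecular coupling to oligomers. The trans-1,2 termini are farther apart than in a cis substrate, so the radical–enolate combination is slower than the processes that compete with it. Fallback (polar instead of oxidative formation of the same bond): starting again from 13, the bis-enolate 14 is silylated with Me3SiCl to the bis(trimethylsilyl enol ether) F1. One equivalent of N-bromosuccinimide converts one enol ether into an α-bromo ketone, giving the bromo ketone silyl enol ether F2 (drawn as the C13 bromide; the C14 regioisomer behaves alike). Bu4NF then frees the remaining enolate, which closes C13–C14 by intramolecular SN2 alkylation (6-exo-tet) and returns to the route at 15.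

**Step 23.** The most likely failure is poor facial selectivity of hydrogen delivery to the C4' radical, because equatorial and axial bromine next to a gem-dimethyl carbon differ little in energy. Over-reduction with loss of bromine is the second risk. Fallback (surface syn-addition instead of radical transfer): 34 is hydrogenated over 5% Rh on Al2O3 (H2, EtOAc), where both hydrogens should add to each bromoalkene from the face opposite the neighbouring axial methyl group. This leads from 34 directly to 35 and makes no new compound (F0).

**Step 18.** The most likely failure is oxidative addition of nickel into the alkenyl C–Br bonds, leading to debromination or oligomers, because bromoalkenes are also competent partners in this coupling. Fallback (halogen-selective lithiation instead of nickel insertion): from 26 the hydrazone F3 is made with N2H4·H2O and oxidised with I2 and tetramethylguanidine to the dienyl iodide F4. With t-BuLi (2 equiv) in Et2O at –100 °C only iodine is exchanged, giving the dienyllithium F5, which is added in excess to 21 at –78 °C and returns to the route at 30.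

**Step 9.** The most likely failure is competing addition at C12 or double addition, or enolisation toward C16 with loss of the trans ring fusion, because the difference between the two carbonyl groups is steric only. Fallback (protect C15, functionalise C12 first): from 15 the less hindered C15 carbonyl is acetalised selectively with 1,2-bis(trimethylsilyloxy)ethane and Me3SiOTf at –78 °C to the mono-acetal F6. The C12 carbonyl is converted through the hydrazone F7 (N2H4·H2O) and Br2 with BTMG into the alkenyl bromide acetal F8. Mild acid hydrolysis gives the bromo ketone F9, whose single carbonyl takes MeMgBr/CeCl3 as in step 9 and returns to the route at 19. This detour also keeps the free C15 hydroxyl out of the Barton step.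

**Step 7.** The most likely failure is aldol condensation of the cis-diketone to a bicyclic enone overtaking epimerisation, since the methyl protons exchange faster than the C16 methine. Fallback (couple first, epimerise afterwards): 12 is submitted to the conditions of step 8 to give the cis-fused dione F10. F10 is then equilibrated at C16 with DBU in toluene, now α to a ring ketone where no aldol path exists, and the C8 side chain drives it to the trans-fused 15.

## Further compounds

F1 | step 8 | tert-butyl(dimethyl){[(1R,2S,3S)-3-methyl-2,3-bis(1-trimethylsilyloxyethenyl)cyclopentyl]methoxy}silane (bis(trimethylsilyl enol ether) of 13) | CC(C)(C)[Si](C)(C)OC[C@@H]1CC[C@](C)(C(=C)O[Si](C)(C)C)[C@H]1C(=C)O[Si](C)(C)C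
F2 | step 8 | 2-bromo-1-[(1S,2S,3R)-3-({[tert-butyl(dimethyl)silyl]oxy}methyl)-1-methyl-2-(1-trimethylsilyloxyethenyl)cyclopentyl]ethan-1-one (C13 bromide) | CC(C)(C)[Si](C)(C)OC[C@@H]1CC[C@](C)(C(=O)CBr)[C@H]1C(=C)O[Si](C)(C)C
F0 | step 23 | none | none
F3 | step 18 | (4-bromo-5,5-dimethylcyclohex-3-en-1-ylidene)hydrazine | CC1(C)CC(=NN)CC=C1Br
F4 | step 18 | 1-bromo-4-iodo-6,6-dimethylcyclohexa-1,3-diene | CC1(C)CC(I)=CC=C1Br
F5 | step 18 | (4-bromo-5,5-dimethylcyclohexa-1,3-dien-1-yl)lithium | CC1(C)CC([Li])=CC=C1Br
F6 | step 9 | 15 as its C15 ethylene acetal (C12 ketone free; trans ring fusion) | CC(C)(C)[Si](C)(C)OC[C@@H]1CC[C@]2(C)C(=O)CCC3(OCCO3)[C@@H]12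
F7 | step 9 | C12 hydrazone of the C15 ethylene acetal | CC(C)(C)[Si](C)(C)OC[C@@H]1CC[C@]2(C)C(=NN)CCC3(OCCO3)[C@@H]12
F8 | step 9 | C12=C13 alkenyl bromide of the C15 ethylene acetal | CC(C)(C)[Si](C)(C)OC[C@@H]1CC[C@]2(C)C(Br)=CCC3(OCCO3)[C@@H]12
F9 | step 9 | (3R,3aS,7aS)-7-bromo-3-({[tert-butyl(dimethyl)silyl]oxy}methyl)-7a-methyl-1,2,3,3a,5,7a-hexahydro-4H-inden-4-one | CC(C)(C)[Si](C)(C)OC[C@@H]1CC[C@]2(C)C(Br)=CCC(=O)[C@@H]12
F10 | step 7 | (1R,3aS,7aR)-1-({[tert-butyl(dimethyl)silyl]oxy}methyl)-3a-methyloctahydro-1H-indene-4,7-dione (cis-fused C16 epimer of 15) | CC(C)(C)[Si](C)(C)OC[C@@H]1CC[C@]2(C)C(=O)CCC(=O)[C@H]12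
A1 | alternative 1 | (1E,6E)-1-bromo-5-({[tert-butyl(dimethyl)silyl]oxy}methyl)-2,7-dimethylnona-1,6,8-trien-3-one | CC(C)(C)[Si](C)(C)OC[C@H](CC(=O)/C(C)=C/Br)/C=C(\C)C=C
A2 | alternative 1 | trans-fused 7-bromo-3-({[tert-butyl(dimethyl)silyl]oxy}methyl)-4,7a-dimethyl-2,3,3a,6,7,7a-hexahydro-1H-inden-1-one | CC(C)(C)[Si](C)(C)OC[C@@H]2CC(=O)[C@]3(C)[C@@H](Br)CC=C(C)[C@@H]23
A3 | alternative 2 | methyl 4-[2-bromo-1,5-dimethyl-5-(trimethylsilyloxy)cyclohexyl]-2-diazo-3-oxobutanoate | COC(=O)C(=[N+]=[N-])C(=O)C[C@]1(C)[C@@H](Br)CC[C@@](C)(O[Si](C)(C)C)C1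
A4 | alternative 2 | methyl 4-bromo-3a,7-dimethyl-2-oxo-7-(trimethylsilyloxy)octahydro-1H-indene-1-carboxylate (trans-fused) | COC(=O)[C@@H]2C(=O)C[C@]3(C)[C@@H](Br)CC[C@@](C)(O[Si](C)(C)C)[C@@H]23
A5 | alternative 3 | 4-hydroxy-2,4-dimethylcyclohex-2-en-1-one (single enantiomer as drawn) | CC1=C[C@](C)(O)CCC1=O
A6 | alternative 3 | [(2-bromoprop-2-en-1-yl)oxy](tert-butyl)dimethylsilane | C=C(Br)CO[Si](C)(C)C(C)(C)C
A7 | alternative 3 | 2-allyl-3-[3-({tert-butyl(dimethyl)silyl}oxy)prop-1-en-2-yl]-4-hydroxy-2,4-dimethylcyclohexan-1-one | C=CC[C@]3(C)C(=O)CC[C@@](C)(O)[C@H]3C(=C)CO[Si](C)(C)C(C)(C)C
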